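## Structural features

Compound 29 is a melampolide-type germacranolide: a ten-membered carbocycle C1–C10 with the C15 methyl on C4 and the C14 methyl ester on C10 of a C1=C10 double bond whose two ring bonds (C2–C1 and C10–C9) are cis (CIP E). Two small rings are trans-fused to neighbouring edges of this ring, an oxirane across C4–C5 and an α-methylene-γ-butyrolactone (O–C12(=O)–C11=C13H2) across C6–C7. Six stereocentres stand in a row, C4 (R), C5 (R), C6 (S), C7 (R), C8 (R) and C9 (S). The epoxide and lactone oxygens on C5/C6 are threo, the lactone substituents on C6/C7 are trans, and O8 (methacrylate) and O9 (acetate) are anti and carry different acyl groups. The fragile groups are the two exocyclic acrylate units (open to nucleophiles, hydrides and radicals), the acid-labile trisubstituted epoxide, the C9 acetate (allylic to the enoate, able to shift to O8) and the lactone acyl group (able to shift to a free O8). The real difficulty is to close the strained ten-membered ring while fixing the geometry of the C1=C10 enoate and keeping O8 and O9 distinguishable. The key step uses two facts: C9 is a carbinol carbon bonded directly to C10, and a C1≡C10 triple bond inside the ring can only be opened by syn addition to the cis ring alkene, so C9–C10 is made by alkynyl addition to a C9 aldehyde and C14 plus the alkene geometry follow together.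

## Logic of the disconnections

29 ⇒ 28 ⇒ 27 ⇒ 26. The two ester C–O bonds at O8 and O9 are cut first. The acrylate-type ester on O8 is the most sensitive group and should come last; O9 is acylated while O8 is still silylated, so the two oxygens never compete. The forward steps must avoid acyl migration between O9 and O8 and must spare the epoxide during silyl removal.

26 ⇒ 25 ⇒ 23. The C10–C14 bond and the C1–H/C10–halogen pair are removed, which turns the cis-enoate into the ring alkyne of 23. This takes away the alkene geometry problem, because any syn addition across C1≡C10 in the ring gives the cis alkene. The forward demand is regiocontrol: the metal must end on C10, next to the free C9 hydroxyl, and the hydride source must not touch C11=C13.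

23 ⇒ 21 (key disconnection). The C9–C10 bond is cut to the C9 aldehyde and the C10 iodoalkyne of 21. The cut opens the ten-membered ring at the only place where a carbinol sits next to an sp carbon, and the linear C2–C1≡C10 unit removes two transannular hydrogens from the closing ring. The forward step needs a non-basic acetylide equivalent that tolerates epoxide, lactone and Michael acceptor, and 1,2-induction from C8.

21 ⇒ 20 ⇒ 19 ⇒ 18 ⇒ 17. These are adjustments only: C9 oxidation level, the C–I bond on the alkyne, and the silyl ether on O8. The alkyne is kept silyl-capped until after the last organometallic fragment coupling, and the aldehyde is unmasked last because it is the most labile function. The demand is a clean distinction between a primary and a secondary silyl ether.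

17 ⇒ 14 + 15. The C7–C8 bond is cut with allyl transposition, so that C13 of 14 carries the halogen and the exocyclic C11=C13 of 17 appears in the bond-forming event. This joins a two-carbon aldehyde to the complete C1–C7/C10–C15 fragment and sets C7 and C8 from the existing C6 centre through a cyclic transition state. An enolate-based union at this bond would leave an acyl group on C9 whose reduction would compete with the lactone; the allylmetal route gives the free C8 hydroxyl and a protected C9 oxygen directly.

14 ⇒ 13 ⇒ 12 ⇒ 11. The C13–Br bond goes back to the silyl ether, and the lactone is opened at C11–C12 and C12–O6 to the hydroxy vinyl iodide 11. The carbonyl carbon is introduced catalytically, so no carboxylic acid derivative has to survive earlier steps. The forward step requires the iodine on C11 to be cis to C6.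

11 ⇒ 10. The two epoxide C–O bonds are cut to the C4=C5 alkene. The free C6 hydroxyl and the methyl group cis to it on C4 then control the face (threo), and no external chiral reagent is needed. The demand is chemoselectivity for C4=C5 over the iodoalkene.

10 ⇒ 8. The C11–I and C7–H bonds are removed to the propargylic alcohol. The hydroxyl-directed anti hydroalumination fixes both the regiochemistry and the alkene geometry needed for the lactone.

8 ⇒ 7 ⇒ 4 + 5. The C6–H bond is cut to the ketone and the C6–C7 bond to an N-methoxy-N-methylamide and a terminal alkyne. All chirality of the route then stems from one catalytic ketone reduction in which an alkynyl and a branched alkenyl group are to be told apart.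

4 ⇒ 3 ⇒ 1 + 2. The C–Si bond and the C4=C5 double bond are cut; the trisubstituted alkene comes from an olefination of a methyl ketone, which puts C15 cis to C6 in the major isomer. The silyl cap is needed so that the alkyne of the electrophile cannot exchange protons with the acetylide in the next step.

## Other disconnections considered

Alternative 1: The lactone C6–O bond is cut, which leads to the germacratrienoic acid A2 with a C6 methylene group. In the forward sense, anodic oxidation of the C12 carboxylate of A2 would give an acyloxy radical, 1,5-hydrogen transfer from the allylic C6–H, a second oxidation and capture of the allyl cation by the carboxylate to give the triene lactone A1; epoxidation of the only electron-rich alkene would then give 29.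
- In its favour: the lactone and the epoxide would be made at the very end and never have to survive other steps, and the last two steps need no protecting groups. On end-game step economy and on exposure of the epoxide the alternative is the better of the two plans.
- Against it: A2 already contains the ten-membered ring, the cis-enoate and both esters, so the ring-closure problem is only moved. The acyloxy radical can lose CO2, can reach the C8–H as well, and the allyl cation can be captured at C4. The C4=C5 alkene and the acrylates are themselves open to oxidation or radical addition at the electrode.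
- Comparison: the chosen plan sets C6 by a catalyst-controlled reduction and builds the lactone by a closed-shell carbonylation, so each centre has a named control element. The alternative depends on selectivity among several C–H bonds and has no close precedent on a substrate of this density.

Alternative 2: The C5–C6 bond is cut, which leads to the acyclic aldehyde A4 with an E-alkenyl iodide at C5. CrCl2 with catalytic NiCl2 would close the ring to the allylic alcohol A3, and lactonisation, directed epoxidation and diol differentiation would follow.
- In its favour: alkenylchromium closures of ten-membered carbocycles have the broadest precedent, the alkene geometry of C4=C5 is transferred from the iodide, and the new C6 hydroxyl can direct the epoxidation in the threo sense. The C14 ester is already present, so no tin and no carbonylation are needed after ring closure; on this point the alternative is the better, and on the metal chemistry of the closure the two plans are equal.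
- Against it: C7 of A4 is both α to the aldehyde and γ to an acrylate, so epimerisation or double-bond migration threatens before closure. C6 is created in the ring-closing event with only 1,2-induction from that labile centre. The cis C1=C10 enoate must be built with defined geometry on an open chain. The acetonide must come off with acid next to an epoxide, and O8 and O9 must then be told apart on a free diol.
- Comparison: the chosen plan closes the ring at a position where the neighbouring centre (C8) is configurationally stable and where the two oxygens are already different. It pays for this with the metalation–carbonylation steps after the closure.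

Alternative 3: The C8=C9 bond is cut, which leads to the triene A6. The second-generation Hoveyda–Grubbs catalyst would close the ring to the dienoate lactone A5, and ring-controlled cis-dihydroxylation (OsO4) of C8=C9, acylations and α-methylenation would follow.
- In its favour: the closure is catalytic and needs no stoichiometric chromium and no tin, A6 lacks the C8 and C9 stereocentres and is shorter to make, and syn-dihydroxylation of a cis ring alkene gives the anti relationship of O8/O9 that 29 has. On reagent economy and on the simplicity of the precursor the alternative is the better.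
- Against it: metathesis to a ten-membered ring is reversible and favours oligomers. The electron-poor 2-(methoxycarbonyl)diene can react through its internal alkene. The face of dihydroxylation rests on ring conformation alone, the resulting diol has no built-in distinction between O8 and O9, and the lactone must be methylenated late in the presence of esters and the epoxide.
- Comparison: the chosen plan has more steps before the ring closure but sets C8 before closure and arrives at the ring with O8 and O9 already differentiated and with the methylene lactone in place. The alternative is shorter to the ring and leaves three selectivity questions for afterwards.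

Key step: step 15

Remark: germacrane numbering is used for all intermediates; the side-chain alkyne is carried as its trimethylsilyl derivative (a spectator group) from step 2 to step 12, and the minor Z isomer of step 1 is removed by chromatography.

Remark: the configurations written for 21 and 23 were checked centre by centre against 29 (same sense at C4–C8; 9S in 23, as acetylation with retention requires), and no descriptor needed correction.

## Route

Step 1
Reactants: 1 hex-5-yn-2-one; 2 diethyl [2-(methoxy(methyl)amino)-2-oxoethyl]phosphonate
Product: 3 (2E)-N-methoxy-N,3-dimethylhept-2-en-6-ynamide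
Conditions: NaH, THF, 0 °C to reflux
Reagents that add atoms: none
Why: Horner–Wadsworth–Emmons olefination of a methyl ketone with an amide-stabilised phosphonate; the longer chain should end trans to the carbonyl group (E), which places C15 cis to C6 as the later epoxidation needs.

Step 2
Reactants: 3 (2E)-N-methoxy-N,3-dimethylhept-2-en-6-ynamide
Product: 4 (2E)-N-methoxy-N,3-dimethyl-7-(trimethylsilyl)hept-2-en-6-ynamide
Conditions: LiN(SiMe3)2, THF, −78 °C; Me3SiCl, −78 to 0 °C
Reagents that add atoms: chlorotrimethylsilane C[Si](C)(C)Cl
Why: C-silylation of a terminal alkyne through its lithium acetylide; the amide base is too hindered to add to the amide and the alkyne C–H is the most acidic site at low temperature.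

Step 3
Reactants: 4 (2E)-N-methoxy-N,3-dimethyl-7-(trimethylsilyl)hept-2-en-6-ynamide; 5 tert-butyldimethyl(prop-2-yn-1-yloxy)silane
Product: 7 (5E)-1-(tert-butyldimethylsilyloxy)-6-methyl-10-(trimethylsilyl)deca-5-en-2,9-diyn-4-one, via lithium acetylide 6 (not isolated)
Conditions: n-BuLi, THF, −78 °C; then 4, −78 to 0 °C; aq. NH4Cl
Reagents that add atoms: none
Why: Acylation of a lithium acetylide by an N-methoxy-N-methylamide, which forms C6–C7; the chelated tetrahedral intermediate stops at the ketone stage, and the silyl cap on the electrophile rules out proton exchange between two alkynes.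

Step 4
Reactants: 7 (5E)-1-(tert-butyldimethylsilyloxy)-6-methyl-10-(trimethylsilyl)deca-5-en-2,9-diyn-4-one
Product: 8 (4R,5E)-1-(tert-butyldimethylsilyloxy)-6-methyl-10-(trimethylsilyl)deca-5-en-2,9-diyn-4-ol
Conditions: (R)-1-methyl-3,3-diphenyltetrahydro-1H,3H-pyrrolo[1,2-c][1,3,2]oxazaborole (0.5 equiv), BH3·SMe2, THF, −30 °C; MeOH
Reagents that add atoms: none
Why: Corey–Bakshi–Shibata reduction of an alkynyl ketone; with the slim alkynyl arm as the small group and the β,β-disubstituted alkenyl arm as the large one, the (R)-catalyst should deliver hydride to the Si face and set C6 as the 4R carbinol; 1,2-reduction is expected because the borane is activated at the carbonyl oxygen.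

Step 5
Reactants: 8 (4R,5E)-1-(tert-butyldimethylsilyloxy)-6-methyl-10-(trimethylsilyl)deca-5-en-2,9-diyn-4-ol
Product: 10 (2Z,4R,5E)-1-(tert-butyldimethylsilyloxy)-2-iodo-6-methyl-10-(trimethylsilyl)deca-2,5-dien-9-yn-4-ol, via cyclic alkenylalanate 9 (not isolated)
Conditions: NaAlH2(OCH2CH2OMe)2, THF, −20 to 0 °C; EtOAc; then I2, −78 °C
Reagents that add atoms: iodine II
Why: Hydroxyl-directed anti hydroalumination of a propargylic alcohol followed by iodinolysis with retention; hydride goes to C7 and aluminium to C11 within a five-membered alkoxyalanate, so iodine ends on C11 cis to C6, and the low temperature should suppress loss of the neighbouring silyloxy group.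

Step 6
Reactants: 10 (2Z,4R,5E)-1-(tert-butyldimethylsilyloxy)-2-iodo-6-methyl-10-(trimethylsilyl)deca-2,5-dien-9-yn-4-ol
Product: 11 (1S,2Z)-4-(tert-butyldimethylsilyloxy)-3-iodo-1-{(2R,3R)-3-methyl-3-[4-(trimethylsilyl)but-3-yn-1-yl]oxiran-2-yl}but-2-en-1-ol
Conditions: mCPBA, NaHCO3, CH2Cl2, −20 to 0 °C
Reagents that add atoms: 3-chloroperoxybenzoic acid OOC(=O)c1cccc(Cl)c1
Why: Hydroxyl-directed peracid epoxidation; 1,3-allylic strain with the C15 methyl holds the C6–H in the alkene plane, so the hydrogen-bonded peracid should reach C4=C5 from the hydroxyl face and give the threo 4R,5R epoxide, while the iodine-bearing alkene is electron-poor and should stay untouched.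

Step 7
Reactants: 11 (1S,2Z)-4-(tert-butyldimethylsilyloxy)-3-iodo-1-{(2R,3R)-3-methyl-3-[4-(trimethylsilyl)but-3-yn-1-yl]oxiran-2-yl}but-2-en-1-ol
Product: 12 (5S)-3-[(tert-butyldimethylsilyloxy)methyl]-5-{(2R,3R)-3-methyl-3-[4-(trimethylsilyl)but-3-yn-1-yl]oxiran-2-yl}furan-2(5H)-one
Conditions: PdCl2(PPh3)2 (cat.), CO (1 atm), i-Pr2NEt, THF, 45 °C
Reagents that add atoms: carbon monoxide [C-]#[O+]
Why: Palladium-catalysed carbonylative lactonisation of a Z-γ-iodoallylic alcohol; oxidative addition, CO insertion and capture of the acylpalladium by the cis C6 hydroxyl should close the butenolide without touching the C6 configuration.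

Step 8
Reactants: 12 (5S)-3-[(tert-butyldimethylsilyloxy)methyl]-5-{(2R,3R)-3-methyl-3-[4-(trimethylsilyl)but-3-yn-1-yl]oxiran-2-yl}furan-2(5H)-one
Product: 13 (5S)-3-(hydroxymethyl)-5-{(2R,3R)-3-methyl-3-[4-(trimethylsilyl)but-3-yn-1-yl]oxiran-2-yl}furan-2(5H)-one
Conditions: HF·pyridine, pyridine, THF, 0 °C
Reagents that add atoms: none
Why: Buffered fluoride cleavage of a primary silyl ether; the pyridine buffer should spare the epoxide and the C–Si bond of the alkyne, and loss of that cap would not harm the following steps.

Step 9
Reactants: 13 (5S)-3-(hydroxymethyl)-5-{(2R,3R)-3-methyl-3-[4-(trimethylsilyl)but-3-yn-1-yl]oxiran-2-yl}furan-2(5H)-one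
Product: 14 (5S)-3-(bromomethyl)-5-{(2R,3R)-3-methyl-3-[4-(trimethylsilyl)but-3-yn-1-yl]oxiran-2-yl}furan-2(5H)-one
Conditions: CBr4, PPh3, CH2Cl2, 0 °C
Reagents that add atoms: tetrabromomethane BrC(Br)(Br)Br
Why: Appel reaction of a primary allylic alcohol under neutral conditions that leave the epoxide and the butenolide alone.

Step 10
Reactants: 14 (5S)-3-(bromomethyl)-5-{(2R,3R)-3-methyl-3-[4-(trimethylsilyl)but-3-yn-1-yl]oxiran-2-yl}furan-2(5H)-one; 15 (tert-butyldimethylsilyloxy)acetaldehyde
Product: 17 (4R,5S)-4-[(1R)-2-(tert-butyldimethylsilyloxy)-1-hydroxyethyl]-3-methylidene-5-{(2R,3R)-3-methyl-3-[4-(trimethylsilyl)but-3-yn-1-yl]oxiran-2-yl}oxolan-2-one, via allylchromium dichloride 16 (not isolated)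
Conditions: CrCl2, THF, 0 °C to rt
Reagents that add atoms: none
Why: Chromium-mediated Barbier (Nozaki–Hiyama) allylation with a 3-(bromomethyl)butenolide, which forms C7–C8 with allyl transposition and unveils C11=C13; the aldehyde should approach C7 anti to the C6 side chain (trans lactone), and the closed chair transition state with the ring-locked E-type allyl unit should give the 7,8-anti carbinol (8R).

Step 11
Reactants: 17 (4R,5S)-4-[(1R)-2-(tert-butyldimethylsilyloxy)-1-hydroxyethyl]-3-methylidene-5-{(2R,3R)-3-methyl-3-[4-(trimethylsilyl)but-3-yn-1-yl]oxiran-2-yl}oxolan-2-one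
Product: 18 8,9-bis-O-(tert-butyldimethylsilyl) ether of 17
Conditions: t-BuMe2SiOTf, 2,6-lutidine, CH2Cl2, −78 °C
Reagents that add atoms: tert-butyldimethylsilyl trifluoromethanesulfonate CC(C)(C)[Si](C)(C)OS(=O)(=O)C(F)(F)F
Why: Silylation of a secondary alcohol with a silyl triflate and a hindered base; at −78 °C it should be much faster than Lewis-acid opening of the epoxide, and it blocks O8 before the lactone acyl group can shift to it.

Step 12
Reactants: 18 8,9-bis-O-(tert-butyldimethylsilyl) ether of 17
Product: 19 C10-iodoalkyne corresponding to 18 (I in place of SiMe3)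
Conditions: N-iodosuccinimide, AgNO3 (cat.), DMF, rt, dark
Reagents that add atoms: N-iodosuccinimide O=C1CCC(=O)N1I
Why: Silver-catalysed iododesilylation of a trimethylsilylalkyne through the silver acetylide; the conditions are neutral and are compatible with silyl ethers, the epoxide and the methylene lactone.

Step 13
Reactants: 19 C10-iodoalkyne corresponding to 18
Product: 20 C9 primary alcohol with O8 still silylated
Conditions: HF·pyridine, pyridine, THF, 0 °C
Reagents that add atoms: none
Why: Selective cleavage of the unhindered primary silyl ether; the secondary ether on O8 is flanked by the branched C7 and should survive, and the buffered acid leaves no free alkoxide that could move the silyl group.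

Step 14
Reactants: 20 C9 primary alcohol with O8 still silylated
Product: 21 (2R)-2-(tert-butyldimethylsilyloxy)-2-[(2S,3S)-2-{(2R,3R)-3-(4-iodobut-3-yn-1-yl)-3-methyloxiran-2-yl}-4-methylidene-5-oxooxolan-3-yl]acetaldehyde
Conditions: 1,1,1-triacetoxy-1,1-dihydro-1,2-benziodoxol-3(1H)-one, NaHCO3, CH2Cl2, 0 °C to rt
Reagents that add atoms: none
Why: Dess–Martin oxidation of a primary alcohol under buffered, non-basic conditions, so the α-silyloxy aldehyde should not epimerise at C8; 21 is used at once.

Step 15
Reactants: 21 (2R)-2-(tert-butyldimethylsilyloxy)-2-[(2S,3S)-2-{(2R,3R)-3-(4-iodobut-3-yn-1-yl)-3-methyloxiran-2-yl}-4-methylidene-5-oxooxolan-3-yl]acetaldehyde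
Product: 23 ten-membered cycloalkynol (C1≡C10; 8-O-silyl; free 9S hydroxyl; 4,5-epoxide and 6,7-lactone as in 29), via alkynylchromium dichloride 22 (not isolated)
Conditions: CrCl2 (excess), NiCl2 (cat.), THF, rt, slow addition, high dilution
Reagents that add atoms: none
Why: CrCl2 reduces NiCl2 to zerovalent nickel, which inserts into the C10–I bond; transmetalation to trivalent chromium gives the alkynylchromium 22, which adds to the chromium-activated C9 aldehyde and forms C9–C10. The closest known reaction type is the Nozaki–Hiyama–Kishi cyclisation of ω-iodoalkynyl aldehydes to ten-membered cycloalkynols. The ring is closed in the 10-exo-trig mode onto the C9 carbonyl, and the linear C2–C1≡C10 segment removes two transannular hydrogens from the closing ring. The new C9 centre should be set by polar 1,2-induction from C8: the non-chelating silyloxy group lies anti to the incoming alkynyl carbon, which gives the 8,9-anti (9S) alcohol. The step needs chemoselectivity for the aldehyde over lactone, epoxide and the C11=C13 acceptor, which the low basicity and low nucleophilicity of the organochromium should secure. It also needs intra- over intermolecular addition, which slow addition at high dilution should secure. The medium is not basic, so C8 should not epimerise.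

Step 16
Reactants: 23 ten-membered cycloalkynol (C1≡C10; 8-O-silyl; free 9S hydroxyl)
Product: 25 C10 vinyl iodide (C1=C10 with cis ring bonds; I on C10; H on C1; free C9 hydroxyl), via vinylstannane 24 (not isolated)
Conditions: Bu3SnH, PdCl2(PPh3)2 (cat.), THF, 0 °C; then I2, NaHCO3, CH2Cl2, −20 °C
Reagents that add atoms: iodine II
Why: Palladium-catalysed syn hydrostannation of a propargylic alcohol, in which the hydroxyl should steer tin to the proximal C10, followed by iododestannylation with retention; syn addition across the ring alkyne can only give the cis ring alkene.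

Step 17
Reactants: 25 C10 vinyl iodide
Product: 26 C14 methyl ester (C1=C10 enoate; free C9 hydroxyl; 8-O-silyl)
Conditions: Pd(PPh3)4 (cat.), CO (1 atm), MeOH, i-Pr2NEt, THF, 40 °C
Reagents that add atoms: carbon monoxide [C-]#[O+]; methanol CO
Why: Palladium-catalysed methoxycarbonylation of a vinyl iodide with retention of alkene geometry; a hindered amine and a limited amount of methanol are chosen so that methanol should not add to C11=C13.

Step 18
Reactants: 26 C14 methyl ester (free C9 hydroxyl)
Product: 27 9-O-acetate of 26
Conditions: Ac2O, pyridine, 4-(dimethylamino)pyridine (cat.), CH2Cl2, 0 °C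
Reagents that add atoms: acetic anhydride CC(=O)OC(C)=O
Why: Acylation of a secondary allylic alcohol with retention at C9; O8 is still silylated, so only O9 can react.

Step 19
Reactants: 27 9-O-acetate of 26
Product: 28 8-hydroxy-9-acetate (free C8 hydroxyl)
Conditions: HF·pyridine, pyridine, THF, 0 °C to rt
Reagents that add atoms: none
Why: Buffered acidic fluoride desilylation; no alkoxide is formed, which should keep the acetate on O9 and the lactone on O6, and the pyridine buffer should protect the epoxide.

Step 20
Reactants: 28 8-hydroxy-9-acetate (free C8 hydroxyl)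
Product: 29 target CNP0153978.4 (4R,5R,6S,7R,8R,9S; 8-O-methacrylate; 9-O-acetate)
Conditions: methacryloyl chloride, Et3N, 4-(dimethylamino)pyridine (cat.), CH2Cl2, 0 °C
Reagents that add atoms: methacryloyl chloride C=C(C)C(Cl)=O
Why: Acylation of the remaining secondary alcohol with an acid chloride at low temperature, fast enough that the neighbouring acetate should not migrate; no stereocentre is touched.

## Compound list

1 | hex-5-yn-2-one | CC(=O)CCC#C | starting material
2 | diethyl [2-(methoxy(methyl)amino)-2-oxoethyl]phosphonate | CCOP(=O)(CC(=O)N(C)OC)OCC | starting material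
3 | (2E)-N-methoxy-N,3-dimethylhept-2-en-6-ynamide | C#CCC/C(C)=C/C(=O)N(C)OC | intermediate
4 | (2E)-N-methoxy-N,3-dimethyl-7-(trimethylsilyl)hept-2-en-6-ynamide | C[Si](C)(C)C#CCC/C(C)=C/C(=O)N(C)OC | intermediate
5 | tert-butyldimethyl(prop-2-yn-1-yloxy)silane | C#CCO[Si](C)(C)C(C)(C)C | starting material
6 | [3-(tert-butyldimethylsilyloxy)prop-1-yn-1-yl]lithium (not isolated) | [Li]C#CCO[Si](C)(C)C(C)(C)C | intermediate
7 | (5E)-1-(tert-butyldimethylsilyloxy)-6-methyl-10-(trimethylsilyl)deca-5-en-2,9-diyn-4-one | C[Si](C)(C)C#CCC/C(C)=C/C(=O)C#CCO[Si](C)(C)C(C)(C)C | intermediate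
8 | (4R,5E)-1-(tert-butyldimethylsilyloxy)-6-methyl-10-(trimethylsilyl)deca-5-en-2,9-diyn-4-ol | CC(C)(C)[Si](C)(C)OCC#C[C@H](O)/C=C(\C)CCC#C[Si](C)(C)C | intermediate
9 | sodium cyclic alkenylalanate of 8 (Al bound to O6 and C11, two 2-methoxyethoxy ligands; not isolated) | [Na+].COCCO[Al-]1(OCCOC)O[C@H](/C=C(\C)CCC#C[Si](C)(C)C)C=C1CO[Si](C)(C)C(C)(C)C | intermediate
10 | (2Z,4R,5E)-1-(tert-butyldimethylsilyloxy)-2-iodo-6-methyl-10-(trimethylsilyl)deca-2,5-dien-9-yn-4-ol | CC(C)(C)[Si](C)(C)OC/C(I)=C/[C@H](O)/C=C(\C)CCC#C[Si](C)(C)C | intermediate
11 | (1S,2Z)-4-(tert-butyldimethylsilyloxy)-3-iodo-1-{(2R,3R)-3-methyl-3-[4-(trimethylsilyl)but-3-yn-1-yl]oxiran-2-yl}but-2-en-1-ol | CC(C)(C)[Si](C)(C)OC/C(I)=C/[C@H](O)[C@H]1O[C@]1(C)CCC#C[Si](C)(C)C | intermediate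
12 | (5S)-3-[(tert-butyldimethylsilyloxy)methyl]-5-{(2R,3R)-3-methyl-3-[4-(trimethylsilyl)but-3-yn-1-yl]oxiran-2-yl}furan-2(5H)-one | CC(C)(C)[Si](C)(C)OCC1=C[C@@H]([C@H]2O[C@]2(C)CCC#C[Si](C)(C)C)OC1=O | intermediate
13 | (5S)-3-(hydroxymethyl)-5-{(2R,3R)-3-methyl-3-[4-(trimethylsilyl)but-3-yn-1-yl]oxiran-2-yl}furan-2(5H)-one | OCC1=C[C@@H]([C@H]2O[C@]2(C)CCC#C[Si](C)(C)C)OC1=O | intermediate
14 | (5S)-3-(bromomethyl)-5-{(2R,3R)-3-methyl-3-[4-(trimethylsilyl)but-3-yn-1-yl]oxiran-2-yl}furan-2(5H)-one | BrCC1=C[C@@H]([C@H]2O[C@]2(C)CCC#C[Si](C)(C)C)OC1=O | intermediate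
15 | (tert-butyldimethylsilyloxy)acetaldehyde | CC(C)(C)[Si](C)(C)OCC=O | starting material
16 | allylchromium dichloride from 14 (Cr on C13; not isolated) | Cl[Cr](Cl)CC1=C[C@@H]([C@H]2O[C@]2(C)CCC#C[Si](C)(C)C)OC1=O | intermediate
17 | (4R,5S)-4-[(1R)-2-(tert-butyldimethylsilyloxy)-1-hydroxyethyl]-3-methylidene-5-{(2R,3R)-3-methyl-3-[4-(trimethylsilyl)but-3-yn-1-yl]oxiran-2-yl}oxolan-2-one | CC(C)(C)[Si](C)(C)OC[C@H](O)[C@H]1C(=C)C(=O)O[C@@H]1[C@H]1O[C@]1(C)CCC#C[Si](C)(C)C | intermediate
18 | 8,9-bis-O-(tert-butyldimethylsilyl) ether of 17 | CC(C)(C)[Si](C)(C)OC[C@H](O[Si](C)(C)C(C)(C)C)[C@H]1C(=C)C(=O)O[C@@H]1[C@H]1O[C@]1(C)CCC#C[Si](C)(C)C | intermediate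
19 | C10-iodoalkyne corresponding to 18 | CC(C)(C)[Si](C)(C)OC[C@H](O[Si](C)(C)C(C)(C)C)[C@H]1C(=C)C(=O)O[C@@H]1[C@H]1O[C@]1(C)CCC#CI | intermediate
20 | C9 primary alcohol (8-O-silyl iodoalkyne lactone epoxide) | OC[C@H](O[Si](C)(C)C(C)(C)C)[C@H]1C(=C)C(=O)O[C@@H]1[C@H]1O[C@]1(C)CCC#CI | intermediate
21 | (2R)-2-(tert-butyldimethylsilyloxy)-2-[(2S,3S)-2-{(2R,3R)-3-(4-iodobut-3-yn-1-yl)-3-methyloxiran-2-yl}-4-methylidene-5-oxooxolan-3-yl]acetaldehyde | CC(C)(C)[Si](C)(C)O[C@@H](C=O)[C@H]1C(=C)C(=O)O[C@@H]1[C@H]1O[C@]1(C)CCC#CI | intermediate
22 | alkynylchromium dichloride from 21 (Cr on C10; not isolated) | CC(C)(C)[Si](C)(C)O[C@@H](C=O)[C@H]1C(=C)C(=O)O[C@@H]1[C@H]1O[C@]1(C)CCC#C[Cr](Cl)Cl | intermediate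
23 | ten-membered cycloalkynol (C1≡C10; 8-O-silyl; 9S hydroxyl; epoxide and lactone as in 29) | CC(C)(C)[Si](C)(C)O[C@@H]1[C@H]2C(=C)C(=O)O[C@@H]2[C@H]2O[C@]2(C)CCC#C[C@@H]1O | intermediate
24 | C10 tributylstannyl alkene from 23 (cis ring alkene; not isolated) | CC(C)(C)[Si](C)(C)O[C@@H]1[C@H]2C(=C)C(=O)O[C@@H]2[C@H]2O[C@]2(C)CC/C=C(/[Sn](CCCC)(CCCC)CCCC)[C@@H]1O | intermediate
25 | C10 vinyl iodide (cis ring alkene; free C9 hydroxyl) | CC(C)(C)[Si](C)(C)O[C@@H]1[C@H]2C(=C)C(=O)O[C@@H]2[C@H]2O[C@]2(C)CC/C=C(/I)[C@@H]1O | intermediate
26 | C14 methyl ester (free C9 hydroxyl; 8-O-silyl) | CC(C)(C)[Si](C)(C)O[C@@H]1[C@H]2C(=C)C(=O)O[C@@H]2[C@H]2O[C@]2(C)CC/C=C(/C(=O)OC)[C@@H]1O | intermediate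
27 | 9-O-acetate of 26 | CC(C)(C)[Si](C)(C)O[C@@H]1[C@H]2C(=C)C(=O)O[C@@H]2[C@H]2O[C@]2(C)CC/C=C(/C(=O)OC)[C@@H]1OC(C)=O | intermediate
28 | 8-hydroxy-9-acetate (desilylated 27) | O[C@@H]1[C@H]2C(=C)C(=O)O[C@@H]2[C@H]2O[C@]2(C)CC/C=C(/C(=O)OC)[C@@H]1OC(C)=O | intermediate
29 | CNP0153978.4 (4R,5R,6S,7R,8R,9S; 8-O-methacrylate; 9-O-acetate; C1=C10 E with cis ring bonds) | C=C(C)C(=O)O[C@@H]1[C@H]2C(=C)C(=O)O[C@@H]2[C@H]2O[C@]2(C)CC/C=C(/C(=O)OC)[C@@H]1OC(C)=O | target

Total step count: 20.
Longest linear sequence: 20 steps, from 1 to 29; compounds 2, 5 and 15 are purchased.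

## Least certain steps

Step 15 (key step). Facial selectivity at C9 may be poor, because the conformation of the closing ring rather than the C8 silyloxy group may decide which aldehyde face the alkynylchromium reaches. Intermolecular addition and reductive loss of iodine may also compete, because the C2–C1≡C10 unit must bend in the transition state. Fallback, which sets C9 by substitution instead of addition control: the cyclisation is run from 21 as written and the (9R)-epimeric cycloalkynol F1 is taken on. A Mitsunobu reaction with formic acid (PPh3, diisopropyl azodicarboxylate) should invert the propargylic centre to the 9S formate F2, and brief methanolysis (KHCO3, MeOH, 0 °C) returns to 23.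

Step 16. Tin may be delivered to C1 instead of C10 if the steric demand of the branched C9 side outweighs the directing hydroxyl. The palladium hydride may also reduce C11=C13, and acid formed from surplus stannane and iodine may open the epoxide. Fallback, which fixes the regiochemistry by conjugation: from 23, Dess–Martin oxidation gives the cyclic ynone F3. Palladium-catalysed hydrostannation (Bu3SnH, Pd(PPh3)4) of an ynone places tin α to the carbonyl and gives the stannyl enone F4. Corey–Bakshi–Shibata reduction with the (S)-oxazaborolidine, with the stannyl-bearing alkenyl arm as the large group, should then return 24, which is iodinated as in step 16.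

Step 10. An open transition state or attack on the face syn to the C6 side chain may erode the C7/C8 relationship, and the lactone acyl group may shift to the new C8 alkoxide. Fallback, which sets C8 by a chiral auxiliary and keeps O8 silylated from the start: (S)-4-benzyl-2-oxazolidinone is acylated with (tert-butyldimethylsilyloxy)acetyl chloride to the glycolate imide F5. Its sodium enolate (NaN(SiMe3)2, THF, −78 °C) should add to 14 by conjugate addition–elimination anti to the C6 side chain and give the imide adduct F6. LiBH4 at 0 °C cleaves the imide to the C9 alcohol F7, and iododesilylation as in step 12 leads to 20.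

Step 6. Epoxidation may be incompletely chemoselective between C4=C5 and the iodoalkene, the iodine may be oxidised, or the threo preference may be weaker than expected on a carbinol flanked by two alkenes. Fallback, which replaces substrate control by reagent control: 10 is first carbonylated as in step 7 to the alkenyl butenolide F8. Shi epoxidation with the D-fructose-derived ketone 1,2:4,5-di-O-isopropylidene-β-D-erythro-2,3-hexodiulo-2,6-pyranose and KHSO5 (K2CO3 buffer, 0 °C) should then give the 4R,5R epoxide 12.

Step 4. The catalyst may not distinguish the alkynyl from the alkenyl arm well enough, which would lower the enantiomeric purity of every later compound. Fallback, which makes C6 by addition instead of reduction: 4 is reduced with i-Bu2AlH to the enal F9. Me2Zn with the ProPhenol ligand 2,6-bis{[2-(hydroxydiphenylmethyl)pyrrolidin-1-yl]methyl}-4-methylphenol (the antipode that directs the alkynyl group to the Si face) should add 5 to F9 and give 8.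

## Further compounds

F1 | step 15 | (9R)-epimer of 23 | CC(C)(C)[Si](C)(C)O[C@@H]1[C@H]2C(=C)C(=O)O[C@@H]2[C@H]2O[C@]2(C)CCC#C[C@H]1O
F2 | step 15 | 9-O-formate of 23 (9S) | CC(C)(C)[Si](C)(C)O[C@@H]1[C@H]2C(=C)C(=O)O[C@@H]2[C@H]2O[C@]2(C)CCC#C[C@@H]1OC=O
F3 | step 16 | cyclic C9 ynone from 23 | CC(C)(C)[Si](C)(C)O[C@@H]1[C@H]2C(=C)C(=O)O[C@@H]2[C@H]2O[C@]2(C)CCC#CC1=O
F4 | step 16 | C10-tributylstannyl C9 enone | CC(C)(C)[Si](C)(C)O[C@@H]1[C@H]2C(=C)C(=O)O[C@@H]2[C@H]2O[C@]2(C)CC/C=C(/[Sn](CCCC)(CCCC)CCCC)C1=O
F5 | step 10 | (4S)-4-benzyl-3-[(tert-butyldimethylsilyloxy)acetyl]-1,3-oxazolidin-2-one | CC(C)(C)[Si](C)(C)OCC(=O)N1[C@@H](Cc2ccccc2)COC1=O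
F6 | step 10 | imide adduct (C7–C8 formed; 8-O-silyl; C9 imide) | CC(C)(C)[Si](C)(C)O[C@@H](C(=O)N1[C@@H](Cc2ccccc2)COC1=O)[C@H]1C(=C)C(=O)O[C@@H]1[C@H]1O[C@]1(C)CCC#C[Si](C)(C)C
F7 | step 10 | C9 primary alcohol with trimethylsilylalkyne (8-O-silyl) | OC[C@H](O[Si](C)(C)C(C)(C)C)[C@H]1C(=C)C(=O)O[C@@H]1[C@H]1O[C@]1(C)CCC#C[Si](C)(C)C
F8 | step 6 | (5R)-3-[(tert-butyldimethylsilyloxy)methyl]-5-[(1E)-2-methyl-6-(trimethylsilyl)hex-1-en-5-yn-1-yl]furan-2(5H)-one | CC(C)(C)[Si](C)(C)OCC1=C[C@@H](/C=C(\C)CCC#C[Si](C)(C)C)OC1=O
F9 | step 4 | (2E)-3-methyl-7-(trimethylsilyl)hept-2-en-6-ynal | C[Si](C)(C)C#CCC/C(C)=C/C=O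
A1 | alternative 1 | 4,5-deoxy target (triene lactone) | C=C(C)C(=O)O[C@@H]1[C@H]2C(=C)C(=O)O[C@@H]2/C=C(\C)CC/C=C(/C(=O)OC)[C@@H]1OC(C)=O
A2 | alternative 1 | germacratrienoic acid (C12 acid; C6 methylene) | C=C(C)C(=O)O[C@@H]1[C@@H](C(=C)C(=O)O)C/C=C(\C)CC/C=C(/C(=O)OC)[C@@H]1OC(C)=O
A3 | alternative 2 | ten-membered allylic alcohol (C6 hydroxyl; 8,9-acetonide) | CC1(C)O[C@@H]2[C@@H](C(=C)C(=O)OC)[C@H](O)/C=C(\C)CC/C=C(/C(=O)OC)[C@@H]2O1
A4 | alternative 2 | acyclic C6 aldehyde with E-alkenyl iodide at C5 (8,9-acetonide) | CC1(C)O[C@H]([C@H](C=O)C(=C)C(=O)OC)[C@@H](O1)/C(C(=O)OC)=C\CC/C(C)=C/I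
A5 | alternative 3 | ten-membered dienoate lactone (cis C8=C9) | C1/C=C(/C(=O)OC)\C=C/[C@H]2CC(=O)O[C@@H]2[C@H]2O[C@]2(C)C1
A6 | alternative 3 | acyclic triene (C7 vinyl lactone with 2-(methoxycarbonyl)diene) | C=C[C@H]1CC(=O)O[C@@H]1[C@H]1O[C@]1(C)CC/C=C(/C(=O)OC)C=C
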